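The 2,5-dihydrofuran ring (O–C8–C7=C6–C5, fused to the trimethylcyclohexane ring at C5–C6) is made by copper-catalysed ring expansion of a vinyl oxirane. Because C5 is the allylic terminus of C6=C7, a cis-7,8-epoxide beside the ring C5=C6 alkene can ionise at C7 and deliver its oxygen, still bound to C8, to C5. One operation closes the ring, turns the C7 stereocentre into the quaternary C5 centre and keeps C8. The precursor is a cis-7,8-epoxy C15 ester whose oxirane configuration is relayed from purchased (S)-but-3-yn-2-ol. The furanoid C15 enal, a cis-diol C15 enal and a C10 bisphosphonate are then joined by two Horner–Wadsworth–Emmons reactions.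

Key step: step 7

Remark: positions are given in carotenoid numbering (furanoid end C1–C15, diol end C1'–C15'). Compounds 1, 3, 8, 13, 20 and 25 are taken as commercially available.

Step 1
Reactants: 1 2,2,6-trimethylcyclohexanone
Product: 2 2,6,6-trimethylcyclohex-1-en-1-yl trifluoromethanesulfonate
Conditions: LiN(iPr)2, THF, −78 → 0 °C; then PhNTf2, 0 °C → rt
Reagents that add atoms: N-phenylbis(trifluoromethanesulfonimide), FC(F)(F)S(=O)(=O)N(c1ccccc1)S(=O)(=O)C(F)(F)F
Why: Enol triflate formation: the base removes the only α-hydrogen and the tetrasubstituted enolate is sulfonylated on oxygen, so one regioisomer results and the stereocentre of 1 disappears.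

Step 2
Reactants: 2 2,6,6-trimethylcyclohex-1-en-1-yl trifluoromethanesulfonate; 3 (S)-but-3-yn-2-ol
Product: 4 (2S)-4-(2,6,6-trimethylcyclohex-1-en-1-yl)but-3-yn-2-ol
Conditions: PdCl2(PPh3)2 (5 mol%), CuI (10 mol%), Et3N, DMF, 50 °C
Reagents that add atoms: none
Why: Sonogashira coupling of the enol triflate with the terminal alkyne; the purchased propargylic stereocentre (C9) is not involved.

Step 3
Reactants: 4 (2S)-4-(2,6,6-trimethylcyclohex-1-en-1-yl)but-3-yn-2-ol
Product: 5 (2S,3Z)-4-(2,6,6-trimethylcyclohex-1-en-1-yl)but-3-en-2-ol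
Conditions: H2 (1 atm), Pd/CaCO3 poisoned with Pb(OAc)2 (Lindlar catalyst), quinoline, EtOAc, 0 °C → rt
Reagents that add atoms: none
Why: Lindlar semi-hydrogenation adds H2 syn to the alkyne to give the (Z)-alkene, quinoline suppressing over-reduction and the tetrasubstituted ring alkene being inert.

Step 4
Reactants: 5 (2S,3Z)-4-(2,6,6-trimethylcyclohex-1-en-1-yl)but-3-en-2-ol
Product: 6 (1S)-1-[(2R,3S)-3-(2,6,6-trimethylcyclohex-1-en-1-yl)oxiran-2-yl]ethan-1-ol
Conditions: VO(acac)2 (5 mol%), t-BuOOH (1.5 equiv), CH2Cl2, 0 °C; chromatography on Et3N-deactivated silica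
Reagents that add atoms: tert-butyl hydroperoxide, CC(C)(C)OO
Why: Hydroxyl-directed vanadium epoxidation: A(1,3) strain in the (Z)-allylic alcohol keeps C9–H in the alkene plane, so the vanadium-bound peroxide reaches only the alkene face on the side of the C9 oxygen and the (S)-carbinol sets both oxirane centres (threo product), while the allylic alkene should react much faster than the remote tetrasubstituted one.

Step 5
Reactants: 6 (1S)-1-[(2R,3S)-3-(2,6,6-trimethylcyclohex-1-en-1-yl)oxiran-2-yl]ethan-1-ol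
Product: 7 1-[(2S,3S)-3-(2,6,6-trimethylcyclohex-1-en-1-yl)oxiran-2-yl]ethan-1-one
Conditions: Dess–Martin periodinane, NaHCO3, CH2Cl2, 0 °C → rt
Reagents that add atoms: none
Why: Dess–Martin oxidation of the secondary alcohol under buffered conditions; the oxirane C–H bonds are not acidic enough to epimerise, so the cis-oxirane is kept.

Step 6
Reactants: 7 1-[(2S,3S)-3-(2,6,6-trimethylcyclohex-1-en-1-yl)oxiran-2-yl]ethan-1-one; 8 triethyl phosphonoacetate
Product: 9 ethyl (2E)-3-[(2R,3S)-3-(2,6,6-trimethylcyclohex-1-en-1-yl)oxiran-2-yl]but-2-enoate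
Conditions: 8, NaH, THF, 0 °C; then 7, 0 °C → rt
Reagents that add atoms: none
Why: Horner–Wadsworth–Emmons olefination of the methyl ketone should give mainly the (E)-enoate with the ester trans to the larger oxiranyl group, the minor (Z)-isomer being removed by chromatography.

Step 7
Reactants: 9 ethyl (2E)-3-[(2R,3S)-3-(2,6,6-trimethylcyclohex-1-en-1-yl)oxiran-2-yl]but-2-enoate
Product: 10 ethyl (2E)-3-[(2S,7aR)-4,4,7a-trimethyl-2,4,5,6,7,7a-hexahydro-1-benzofuran-2-yl]but-2-enoate
Conditions: Cu(hfacac)2 (5 mol%), toluene, 60–80 °C, stopped at full conversion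
Reagents that add atoms: none
Why: Cu(hfacac)2 binds the oxirane oxygen and the allylic C7–O bond ionises with contact-ion-pair character to the C5–C6–C7 allyl cation (tertiary at C5), while the C8–O bond, flanked by the electron-poor enoate, stays intact, and the oxygen on C8 then bonds to C5. The closest known reaction is the copper-catalysed ring expansion of vinyl oxiranes to 2,5-dihydrofurans, a formal [1,3]-oxygen shift. The dihydrofuran closes by attack of the C8 oxygen on the far terminus of the allyl cation, a five-membered closure that leaves C6=C7 inside the new ring while the oxirane opens. The quaternary centre C5 is set by suprafacial transfer: the oxygen leaves C7 and arrives at C5 on the same face of the allyl plane, and in the reactive conformer (C7–H towards the gem-dimethyl carbon, C8 towards the C5 methyl) the cis-oxirane then places the butenoate chain and the C5 methyl on the same face of the new ring, i.e. (2S,7aR); C8 keeps its configuration because its C–O bond is never broken. The step needs ionisation at C7 and not at C8 (secured by the tetrasubstituted alkene against the enoate), ring closure faster than rotation about C7–C8 or 1,2-hydride shift (favoured by the non-polar solvent and the tight ion pair), and a temperature low enough to avoid Cope rearrangement of the cis-dialkenyl oxirane (retarded by the inward-pointing C5 methyl).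

Step 8
Reactants: 10 ethyl (2E)-3-[(2S,7aR)-4,4,7a-trimethyl-2,4,5,6,7,7a-hexahydro-1-benzofuran-2-yl]but-2-enoate
Product: 11 (2E)-3-[(2S,7aR)-4,4,7a-trimethyl-2,4,5,6,7,7a-hexahydro-1-benzofuran-2-yl]but-2-en-1-ol
Conditions: iBu2AlH (2.2 equiv), CH2Cl2, −78 °C; aqueous potassium sodium tartrate
Reagents that add atoms: none
Why: iBu2AlH reduces the enoate 1,2 to the allylic alcohol at low temperature without touching the allylic ether or either stereocentre.

Step 9
Reactants: 11 (2E)-3-[(2S,7aR)-4,4,7a-trimethyl-2,4,5,6,7,7a-hexahydro-1-benzofuran-2-yl]but-2-en-1-ol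
Product: 12 (2E)-3-[(2S,7aR)-4,4,7a-trimethyl-2,4,5,6,7,7a-hexahydro-1-benzofuran-2-yl]but-2-enal
Conditions: activated MnO2 (excess), CH2Cl2, rt
Reagents that add atoms: none
Why: MnO2 oxidises only the primary allylic alcohol under neutral conditions, which avoids acid- or base-induced epimerisation at C8.

Step 10
Reactants: 13 β-cyclocitral (2,6,6-trimethylcyclohex-1-ene-1-carbaldehyde)
Product: 14 β-cyclogeraniol ((2,6,6-trimethylcyclohex-1-en-1-yl)methanol)
Conditions: NaBH4, MeOH, 0 °C
Reagents that add atoms: none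
Why: NaBH4 1,2-reduction of the hindered enal gives the allylic alcohol.

Step 11
Reactants: 14 β-cyclogeraniol
Product: 15 [(1R,6R)-2,2,6-trimethyl-7-oxabicyclo[4.1.0]heptan-1-yl]methanol
Conditions: Ti(OiPr)4 (10 mol%), D-(−)-diethyl tartrate (12 mol%), t-BuOOH, 4 Å molecular sieves, CH2Cl2, −20 °C
Reagents that add atoms: tert-butyl hydroperoxide, CC(C)(C)OO
Why: Sharpless asymmetric epoxidation: the titanium tartrate complex delivers oxygen to one face of the tetrasubstituted allylic alcohol, and D-(−)-diethyl tartrate (the antipode of the tartrate that gives (2S,3S)-epoxides from geraniol-type alcohols) sets the methyl-bearing C–O centre, the future C5', as R.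

Step 12
Reactants: 15 [(1R,6R)-2,2,6-trimethyl-7-oxabicyclo[4.1.0]heptan-1-yl]methanol
Product: 16 (1S,6R)-1-(iodomethyl)-2,2,6-trimethyl-7-oxabicyclo[4.1.0]heptane
Conditions: PPh3, I2, imidazole, toluene/MeCN, 0 → 50 °C
Reagents that add atoms: iodine, II
Why: Appel-type iodination: the alkoxyphosphonium ion is displaced by iodide in an SN2 reaction at the primary carbon, leaving the oxirane untouched (the descriptor at C1 changes only because of the priority of iodine).

Step 13
Reactants: 16 (1S,6R)-1-(iodomethyl)-2,2,6-trimethyl-7-oxabicyclo[4.1.0]heptane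
Product: 17 (1R)-1,3,3-trimethyl-2-methylidenecyclohexan-1-ol
Conditions: Zn dust, AcOH, EtOH, 60 °C
Reagents that add atoms: none
Why: Zinc inserts into the C–I bond and β-elimination opens the oxirane (reductive epoxide fragmentation), giving the transposed tertiary allylic alcohol with its C–O stereocentre unchanged.

Step 14
Reactants: 17 (1R)-1,3,3-trimethyl-2-methylidenecyclohexan-1-ol
Product: 18 (2R)-2-hydroxy-2,6,6-trimethylcyclohexan-1-one
Conditions: O3, CH2Cl2/MeOH, −78 °C; then Me2S, −78 °C → rt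
Reagents that add atoms: ozone, [O-][O+]=O
Why: Ozonolysis with reductive work-up cleaves the 1,1-disubstituted alkene to the ketone; the tertiary carbinol has no α-hydrogen and cannot epimerise.

Step 15
Reactants: 18 (2R)-2-hydroxy-2,6,6-trimethylcyclohexan-1-one
Product: 19 (2R)-2,6,6-trimethyl-2-[(trimethylsilyl)oxy]cyclohexan-1-one
Conditions: Me3SiOTf, 2,6-lutidine, CH2Cl2, −78 → 0 °C
Reagents that add atoms: trimethylsilyl trifluoromethanesulfonate, C[Si](C)(C)OS(=O)(=O)C(F)(F)F
Why: Silylation of the tertiary alcohol gives a non-chelating α-silyloxy ketone for the next step.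

Step 16
Reactants: 19 (2R)-2,6,6-trimethyl-2-[(trimethylsilyl)oxy]cyclohexan-1-one; 20 (2E)-3-methylpent-2-en-4-yn-1-ol
Product: 22 (1R,2R)-1-[(3E)-5-hydroxy-3-methylpent-3-en-1-yn-1-yl]-2,6,6-trimethylcyclohexane-1,2-diol, via silyl-protected adduct 21 (not isolated)
Conditions: 20, n-BuLi (2 equiv), THF, −78 → 0 °C; then 19, −78 °C → rt; then K2CO3, MeOH, rt
Reagents that add atoms: none
Why: 1,2-Addition of the lithium acetylide to the non-enolisable ketone under polar Felkin–Anh control: in the chair with axial C–OSiMe3 the nucleophile enters axially, anti to that C–O bond and away from the axial methyl groups, so the new hydroxyl should be cis to the silyloxy group, and K2CO3/MeOH then removes the silyl group.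

Step 17
Reactants: 22 (1R,2R)-1-[(3E)-5-hydroxy-3-methylpent-3-en-1-yn-1-yl]-2,6,6-trimethylcyclohexane-1,2-diol
Product: 23 (1S,2R)-1-[(1E,3E)-5-hydroxy-3-methylpenta-1,3-dien-1-yl]-2,6,6-trimethylcyclohexane-1,2-diol
Conditions: NaAlH2(OCH2CH2OMe)2 (Red-Al, excess), THF, 0 °C → rt; aqueous potassium sodium tartrate
Reagents that add atoms: none
Why: Red-Al adds hydride to the alkyne through the propargylic alkoxyaluminate (trans-hydroalumination) and protonolysis gives the (E)-alkene; the descriptor at C1 changes only through CIP priorities.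

Step 18
Reactants: 23 (1S,2R)-1-[(1E,3E)-5-hydroxy-3-methylpenta-1,3-dien-1-yl]-2,6,6-trimethylcyclohexane-1,2-diol
Product: 24 (2E,4E)-5-[(1S,2R)-1,2-dihydroxy-2,6,6-trimethylcyclohexyl]-3-methylpenta-2,4-dienal
Conditions: IBX, DMSO, rt
Reagents that add atoms: none
Why: IBX oxidises the primary allylic alcohol to the enal and leaves the di-tertiary diol untouched, without glycol cleavage.

Step 19
Reactants: 25 (2E,4E,6E)-2,7-dimethylocta-2,4,6-trienedial
Product: 26 (2E,4E,6E)-2,7-dimethylocta-2,4,6-triene-1,8-diol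
Conditions: NaBH4, MeOH/THF, 0 °C
Reagents that add atoms: none
Why: NaBH4 reduces both aldehydes to the allylic diol with retention of the all-E triene.

Step 20
Reactants: 26 (2E,4E,6E)-2,7-dimethylocta-2,4,6-triene-1,8-diol
Product: 27 (2E,4E,6E)-1,8-dibromo-2,7-dimethylocta-2,4,6-triene
Conditions: PBr3, pyridine (cat.), Et2O, −10 °C, dark
Reagents that add atoms: phosphorus tribromide, BrP(Br)Br
Why: PBr3 converts the primary allylic alcohols into bromides by SN2 displacement at low temperature, which keeps the double-bond positions and geometry.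

Step 21
Reactants: 27 (2E,4E,6E)-1,8-dibromo-2,7-dimethylocta-2,4,6-triene
Product: 28 tetraethyl [(2E,4E,6E)-2,7-dimethylocta-2,4,6-triene-1,8-diyl]bis(phosphonate)
Conditions: P(OEt)3 (neat), 100 °C
Reagents that add atoms: triethyl phosphite, CCOP(OCC)OCC
Why: Michaelis–Arbuzov reaction of the allylic dibromide with triethyl phosphite.

Step 22
Reactants: 24 (2E,4E)-5-[(1S,2R)-1,2-dihydroxy-2,6,6-trimethylcyclohexyl]-3-methylpenta-2,4-dienal; 28 tetraethyl [(2E,4E,6E)-2,7-dimethylocta-2,4,6-triene-1,8-diyl]bis(phosphonate)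
Product: 29 diethyl [(2E,4E,6E,8E,10E,12E)-13-[(1S,2R)-1,2-dihydroxy-2,6,6-trimethylcyclohexyl]-2,7,11-trimethyltrideca-2,4,6,8,10,12-hexaen-1-yl]phosphonate
Conditions: 28 (3 equiv), NaN(SiMe3)2 (3 equiv), THF, −78 °C; then slow addition of 24, −78 → 0 °C; excess 28 recovered
Reagents that add atoms: none
Why: Horner–Wadsworth–Emmons reaction of the allylic phosphonate anion with the enal should give the (E)-alkene; the excess of 28 restricts the reaction to one end, and the free tertiary hydroxyls are tolerated because tertiary alkoxides are themselves suitable bases for such phosphonates.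

Step 23
Reactants: 29 diethyl [(2E,4E,6E,8E,10E,12E)-13-[(1S,2R)-1,2-dihydroxy-2,6,6-trimethylcyclohexyl]-2,7,11-trimethyltrideca-2,4,6,8,10,12-hexaen-1-yl]phosphonate; 12 (2E)-3-[(2S,7aR)-4,4,7a-trimethyl-2,4,5,6,7,7a-hexahydro-1-benzofuran-2-yl]but-2-enal
Product: 30 (5R,8S,5'R,6'S)-5,8-epoxy-5,8,5',6'-tetrahydro-β,β-carotene-5',6'-diol
Conditions: 29, NaN(SiMe3)2, THF, −78 °C; then 12, −78 → 0 °C, dark, argon
Reagents that add atoms: none
Why: The second Horner–Wadsworth–Emmons reaction forms the (E)-C11=C12 bond, and adding 12 to the preformed anion at low temperature avoids epimerisation at C8.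

Compound list

1 | 2,2,6-trimethylcyclohexanone | CC1CCCC(C)(C)C1=O | starting material
2 | 2,6,6-trimethylcyclohex-1-en-1-yl trifluoromethanesulfonate | CC1=C(OS(=O)(=O)C(F)(F)F)C(C)(C)CCC1 | intermediate
3 | (S)-but-3-yn-2-ol | C[C@H](O)C#C | starting material
4 | (2S)-4-(2,6,6-trimethylcyclohex-1-en-1-yl)but-3-yn-2-ol | C[C@H](O)C#CC1=C(C)CCCC1(C)C | intermediate
5 | (2S,3Z)-4-(2,6,6-trimethylcyclohex-1-en-1-yl)but-3-en-2-ol | C[C@H](O)/C=C\C1=C(C)CCCC1(C)C | intermediate
6 | (1S)-1-[(2R,3S)-3-(2,6,6-trimethylcyclohex-1-en-1-yl)oxiran-2-yl]ethan-1-ol | C[C@H](O)[C@H]1O[C@H]1C2=C(C)CCCC2(C)C | intermediate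
7 | 1-[(2S,3S)-3-(2,6,6-trimethylcyclohex-1-en-1-yl)oxiran-2-yl]ethan-1-one | CC(=O)[C@H]1O[C@H]1C2=C(C)CCCC2(C)C | intermediate
8 | triethyl phosphonoacetate | CCOC(=O)CP(=O)(OCC)OCC | starting material
9 | ethyl (2E)-3-[(2R,3S)-3-(2,6,6-trimethylcyclohex-1-en-1-yl)oxiran-2-yl]but-2-enoate | CCOC(=O)/C=C(\C)[C@H]1O[C@H]1C2=C(C)CCCC2(C)C | intermediate
10 | ethyl (2E)-3-[(2S,7aR)-4,4,7a-trimethyl-2,4,5,6,7,7a-hexahydro-1-benzofuran-2-yl]but-2-enoate | CCOC(=O)/C=C(\C)[C@@H]1C=C2C(C)(C)CCC[C@@]2(C)O1 | intermediate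
11 | (2E)-3-[(2S,7aR)-4,4,7a-trimethyl-2,4,5,6,7,7a-hexahydro-1-benzofuran-2-yl]but-2-en-1-ol | OC/C=C(\C)[C@@H]1C=C2C(C)(C)CCC[C@@]2(C)O1 | intermediate
12 | (2E)-3-[(2S,7aR)-4,4,7a-trimethyl-2,4,5,6,7,7a-hexahydro-1-benzofuran-2-yl]but-2-enal | O=C/C=C(\C)[C@@H]1C=C2C(C)(C)CCC[C@@]2(C)O1 | intermediate
13 | β-cyclocitral | CC1=C(C=O)C(C)(C)CCC1 | starting material
14 | β-cyclogeraniol | CC1=C(CO)C(C)(C)CCC1 | intermediate
15 | [(1R,6R)-2,2,6-trimethyl-7-oxabicyclo[4.1.0]heptan-1-yl]methanol | C[C@@]12CCCC(C)(C)[C@]1(CO)O2 | intermediate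
16 | (1S,6R)-1-(iodomethyl)-2,2,6-trimethyl-7-oxabicyclo[4.1.0]heptane | C[C@@]12CCCC(C)(C)[C@]1(CI)O2 | intermediate
17 | (1R)-1,3,3-trimethyl-2-methylidenecyclohexan-1-ol | C[C@@]1(O)CCCC(C)(C)C1=C | intermediate
18 | (2R)-2-hydroxy-2,6,6-trimethylcyclohexan-1-one | C[C@@]1(O)CCCC(C)(C)C1=O | intermediate
19 | (2R)-2,6,6-trimethyl-2-[(trimethylsilyl)oxy]cyclohexan-1-one | C[C@@]1(O[Si](C)(C)C)CCCC(C)(C)C1=O | intermediate
20 | (2E)-3-methylpent-2-en-4-yn-1-ol | OC/C=C(\C)C#C | starting material
21 | (1R,2R)-1-[(3E)-5-hydroxy-3-methylpent-3-en-1-yn-1-yl]-2,6,6-trimethyl-2-[(trimethylsilyl)oxy]cyclohexan-1-ol (silyl-protected adduct) | OC/C=C(\C)C#C[C@]1(O)C(C)(C)CCC[C@@]1(C)O[Si](C)(C)C | intermediate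
22 | (1R,2R)-1-[(3E)-5-hydroxy-3-methylpent-3-en-1-yn-1-yl]-2,6,6-trimethylcyclohexane-1,2-diol | OC/C=C(\C)C#C[C@]1(O)C(C)(C)CCC[C@@]1(C)O | intermediate
23 | (1S,2R)-1-[(1E,3E)-5-hydroxy-3-methylpenta-1,3-dien-1-yl]-2,6,6-trimethylcyclohexane-1,2-diol | OC/C=C(C)/C=C/[C@]1(O)C(C)(C)CCC[C@@]1(C)O | intermediate
24 | (2E,4E)-5-[(1S,2R)-1,2-dihydroxy-2,6,6-trimethylcyclohexyl]-3-methylpenta-2,4-dienal | O=C/C=C(C)/C=C/[C@]1(O)C(C)(C)CCC[C@@]1(C)O | intermediate
25 | (2E,4E,6E)-2,7-dimethylocta-2,4,6-trienedial | O=C/C(C)=C/C=C/C=C(\C)C=O | starting material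
26 | (2E,4E,6E)-2,7-dimethylocta-2,4,6-triene-1,8-diol | OC/C(C)=C/C=C/C=C(\C)CO | intermediate
27 | (2E,4E,6E)-1,8-dibromo-2,7-dimethylocta-2,4,6-triene | BrC/C(C)=C/C=C/C=C(\C)CBr | intermediate
28 | tetraethyl [(2E,4E,6E)-2,7-dimethylocta-2,4,6-triene-1,8-diyl]bis(phosphonate) | CCOP(=O)(OCC)C/C(C)=C/C=C/C=C(\C)CP(=O)(OCC)OCC | intermediate
29 | diethyl [(2E,4E,6E,8E,10E,12E)-13-[(1S,2R)-1,2-dihydroxy-2,6,6-trimethylcyclohexyl]-2,7,11-trimethyltrideca-2,4,6,8,10,12-hexaen-1-yl]phosphonate | CCOP(=O)(OCC)C/C(C)=C/C=C/C=C(C)/C=C/C=C(C)/C=C/[C@]1(O)C(C)(C)CCC[C@@]1(C)O | intermediate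
30 | (5R,8S,5'R,6'S)-5,8-epoxy-5,8,5',6'-tetrahydro-β,β-carotene-5',6'-diol | CC(/C=C/C=C(C)/C=C/[C@]1(O)C(C)(C)CCC[C@@]1(C)O)=C\C=C\C=C(C)\C=C\C=C(/C)[C@@H]1C=C2C(C)(C)CCC[C@@]2(C)O1 | target

Total step count: 23.
Longest linear sequence: 11 steps (steps 10–18, then 22 and 23).

Steps most likely to fail

Step 7. The ion pair may lose its memory: rotation about C7–C8 before closure, or re-ionisation of the product at the allylic C5–O bond, would erode the C5 configuration. Competing pathways are a 1,2-hydride shift to a ketone, proton loss to a dienol, and thermal Cope rearrangement of the cis-dialkenyl oxirane. The fallback sets out from 9 and is stepwise: MgBr2·OEt2 in Et2O at −20 °C should open the oxirane at the allylic C7 with inversion to the bromohydrin ethyl (2E,4R,5R)-5-bromo-4-hydroxy-3-methyl-5-(2,6,6-trimethylcyclohex-1-en-1-yl)pent-2-enoate F1. AgOTf with 2,6-di-tert-butylpyridine in CH2Cl2 at −40 °C then ionises the allylic bromide and the C8 hydroxyl closes on C5. This route is not expected to be stereospecific at C5, so 10 would have to be separated by chromatography from its epimer ethyl (2E)-3-[(2S,7aS)-4,4,7a-trimethyl-2,4,5,6,7,7a-hexahydro-1-benzofuran-2-yl]but-2-enoate F2. The route is rejoined at 10.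

Step 4. Oxygen transfer may go partly to the tetrasubstituted ring alkene, the threo/erythro selectivity of the vanadium transition state may be modest, and the Lewis-acidic metal may open the sensitive vinyl oxirane.

Step 16. Addition may occur through the ring-flipped or a chelated conformer and give the trans-diol, or the doubly α-quaternary ketone may be too hindered to react. The fallback sets out from 17 and builds the cis-diol by hydrogen-bond-directed osmylation. OsO4·TMEDA (CH2Cl2, −78 °C; then aqueous Na2SO3) should add syn to the tertiary hydroxyl and give (1R,2R)-1-(hydroxymethyl)-2,6,6-trimethylcyclohexane-1,2-diol F3. Parikh–Doering oxidation (SO3·pyridine, DMSO, iPr2NEt) gives (1S,2R)-1,2-dihydroxy-2,6,6-trimethylcyclohexane-1-carbaldehyde F4. Horner–Wadsworth–Emmons reaction with ethyl (2E)-4-(diethoxyphosphoryl)-3-methylbut-2-enoate and NaN(SiMe3)2 gives ethyl (2E,4E)-5-[(1S,2R)-1,2-dihydroxy-2,6,6-trimethylcyclohexyl]-3-methylpenta-2,4-dienoate F5. Reduction with iBu2AlH returns the route at 23.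

Further compounds

F1 | step 7 | ethyl (2E,4R,5R)-5-bromo-4-hydroxy-3-methyl-5-(2,6,6-trimethylcyclohex-1-en-1-yl)pent-2-enoate | CCOC(=O)/C=C(\C)[C@@H](O)[C@H](Br)C1=C(C)CCCC1(C)C
F2 | step 7 | ethyl (2E)-3-[(2S,7aS)-4,4,7a-trimethyl-2,4,5,6,7,7a-hexahydro-1-benzofuran-2-yl]but-2-enoate | CCOC(=O)/C=C(\C)[C@@H]1C=C2C(C)(C)CCC[C@]2(C)O1
F3 | step 16 | (1R,2R)-1-(hydroxymethyl)-2,6,6-trimethylcyclohexane-1,2-diol | OC[C@]1(O)C(C)(C)CCC[C@@]1(C)O
F4 | step 16 | (1S,2R)-1,2-dihydroxy-2,6,6-trimethylcyclohexane-1-carbaldehyde | O=C[C@]1(O)C(C)(C)CCC[C@@]1(C)O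
F5 | step 16 | ethyl (2E,4E)-5-[(1S,2R)-1,2-dihydroxy-2,6,6-trimethylcyclohexyl]-3-methylpenta-2,4-dienoate | CCOC(=O)/C=C(C)/C=C/[C@]1(O)C(C)(C)CCC[C@@]1(C)O
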